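**Retrosynthetic overview**
1. The target comes from its mono-benzyl ether by hydrogenolysis. The tetrahydrofuran O1–C7 bond is closed just before, by intramolecular oxa-Michael (1,6-) addition of the C9′ primary OH to a p-quinone methide generated at C7 of an acyclic triol; this sets C7.
2. The triol comes from LiAlH4 reduction of a 2,3-cis-3,4-trans γ-lactone acid, a temporary template carrying C7′, C8′ and C8.
3. C7–C8 is made by alkylating the lactone-acid dianion with a vanillin-derived benzylic bromide, anti to both ring substituents.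
4. C7′–C8′ is made by an auxiliary-controlled MgCl2-catalysed anti-aldol of a succinyl oxazolidinone with O-benzylvanillin, followed by auxiliary cleavage and lactonisation.
5. Ring order: the temporary γ-lactone first (opened again later), the tetrahydrofuran last. Three branches converge: two vanillin-derived arenes and a C4 succinate core.

Assumption: lignan locants are used (C7/C8/C9 = ring-aryl half, C7′/C8′/C9′ = carbinol half), the target is read as the all-trans (7S,8R,7′S,8′S) isomer, and ancillary reagents (BnBr, PivCl, TMSCl and the like) are treated as reagents, not numbered compounds.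

**Branch A – benzylic bromide**

Step 1
Reactants: 1, vanillin
Product: 2, 4-formyl-2-methoxyphenyl pivalate
Conditions: PivCl, Et3N, DMAP (cat.), CH2Cl2, 0 °C → rt
Reagents that add atoms: pivaloyl chloride, CC(C)(C)C(=O)Cl
Why: Phenol O-acylation; the pivalate stabilises the later benzylic bromide, survives amide base at –78 °C and is removed without an extra step in the LiAlH4 reduction.

Step 2
Reactants: 2, 4-formyl-2-methoxyphenyl pivalate
Product: 3, 4-(hydroxymethyl)-2-methoxyphenyl pivalate
Conditions: NaBH4, MeOH–THF, 0 °C
Reagents that add atoms: none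
Why: Chemoselective borohydride reduction of the aldehyde; the hindered aryl ester is untouched.

Step 3
Reactants: 3, 4-(hydroxymethyl)-2-methoxyphenyl pivalate
Product: 4, 4-(bromomethyl)-2-methoxyphenyl pivalate
Conditions: PBr3, CH2Cl2, 0 °C
Reagents that add atoms: phosphorus tribromide, BrP(Br)Br
Why: SN2 bromination of a primary benzylic alcohol.

**Branch B – aldehyde**

Step 4
Reactants: 1, vanillin
Product: 5, 4-(benzyloxy)-3-methoxybenzaldehyde
Conditions: BnBr, K2CO3, DMF, 60 °C
Reagents that add atoms: benzyl bromide, BrCc1ccccc1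
Why: Williamson etherification; the benzyl ether survives LiOOH, LiHMDS, LiAlH4 and DDQ.

**Core and endgame**

Step 5
Reactants: 6, (S)-4-benzyl-1,3-oxazolidin-2-one; 7, methyl 4-chloro-4-oxobutanoate
Product: 8, methyl 4-[(4S)-4-benzyl-2-oxo-1,3-oxazolidin-3-yl]-4-oxobutanoate
Conditions: n-BuLi, THF, –78 °C; then 7, –78 → 0 °C
Reagents that add atoms: none
Why: N-acylation of the lithiated Evans auxiliary by the acid chloride.

Step 6
Reactants: 8, succinyl imide; 5, 4-(benzyloxy)-3-methoxybenzaldehyde
Product: 9, methyl (3R)-3-{(S)-[4-(benzyloxy)-3-methoxyphenyl][(trimethylsilyl)oxy]methyl}-4-[(4S)-4-benzyl-2-oxo-1,3-oxazolidin-3-yl]-4-oxobutanoate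
Conditions: MgCl2 (20 mol %), Et3N, TMSCl, EtOAc, rt, 24 h
Reagents that add atoms: chlorotrimethylsilane, C[Si](C)(C)Cl
Why: Evans Mg-halide-catalysed direct anti-aldol (soft enolisation of the imide only; TMSCl traps the aldolate). The chelated (Z)-enolate of the (S)-benzyl auxiliary is attacked on the face away from the benzyl group through a boat-like transition state, setting C8′ and C7′ in the anti relationship.

Step 7
Reactants: 9, silylated anti-aldol adduct
Product: 10, (2S,3R)-2-[4-(benzyloxy)-3-methoxyphenyl]-5-oxooxolane-3-carboxylic acid (2,3-cis)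
Conditions: LiOH, 30% H2O2, THF–H2O, 0 °C → rt; Na2SO3; then 1 M HCl to pH 2, rt
Reagents that add atoms: hydrogen peroxide (as LiOOH), OO (supplies the OH oxygen of the new CO2H)
Why: Evans LiOOH cleavage of the exocyclic imide (auxiliary 6 recovered), with ester saponification and O-desilylation. On acidification the γ-hydroxy acid lactonises by acyl substitution at C9, so C7′–O and C8′ keep their configuration (anti-aldol gives the cis-lactone).

Step 8
Reactants: 10, cis-lactone acid; 4, 4-(bromomethyl)-2-methoxyphenyl pivalate
Product: 11, (2S,3R,4R)-2-[4-(benzyloxy)-3-methoxyphenyl]-4-{[3-methoxy-4-(pivaloyloxy)phenyl]methyl}-5-oxooxolane-3-carboxylic acid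
Conditions: LiHMDS (2.3 equiv), THF, –78 °C, 1 h; then 4, –78 → –30 °C; AcOH quench
Reagents that add atoms: none
Why: Carboxylate/lactone-enolate dianion alkylation (SN2 on the benzylic bromide). Only C8–H2 is enolisable, and the electrophile enters opposite the cis-disposed aryl and carboxylate groups, setting C8 trans to C8′.

Step 9
Reactants: 11, alkylated lactone acid
Product: 12, (2S,3R)-2-{(S)-[4-(benzyloxy)-3-methoxyphenyl](hydroxy)methyl}-3-[(4-hydroxy-3-methoxyphenyl)methyl]butane-1,4-diol
Conditions: LiAlH4 (excess), THF, 0 → 50 °C; Rochelle salt work-up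
Reagents that add atoms: none
Why: Global hydride reduction: lactone to C9H2OH plus free C7′–OH, acid to C9′H2OH, aryl pivalate to free phenol. The benzyl ether and all three stereocentres are untouched.

Step 10
Reactants: 12, phenolic triol
Product: 13, 4-[(2S,3R,4S)-4-{(S)-[4-(benzyloxy)-3-methoxyphenyl](hydroxy)methyl}-3-(hydroxymethyl)oxolan-2-yl]-2-methoxyphenol
Conditions: DDQ (1.0 equiv, slow addition), CH2Cl2–1,4-dioxane, –20 → 0 °C
Reagents that add atoms: none
Why: DDQ dehydrogenates the free p-alkylphenol to a p-quinone methide; the C9′ primary OH adds in a 5-exo-trig intramolecular oxa-Michael (1,6-conjugate) addition and the ring rearomatises. The aryl group ends up trans to the C8 CH2OH (C7 = S, all-trans ring, also the thermodynamic outcome because the addition is reversible). Closure through the secondary C7′–OH would give a 3,4-cis ring and is disfavoured.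

Step 11
Reactants: 13, mono-benzyl ether
Product: 14, 4-[(2S,3R,4S)-4-[(S)-hydroxy(4-hydroxy-3-methoxyphenyl)methyl]-3-(hydroxymethyl)oxolan-2-yl]-2-methoxyphenol (target, CID 21630005)
Conditions: H2 (1 atm), 10% Pd/C, EtOAc–MeOH, rt
Reagents that add atoms: none
Why: Hydrogenolysis of the aryl benzyl ether; at 1 atm in neutral solvent the benzylic alcohol and the 2-aryl-THF C–O bond are kept and no stereocentre is touched.

**Compound list**
1 | vanillin | COc1cc(C=O)ccc1O | starting material
2 | 4-formyl-2-methoxyphenyl pivalate | COc1cc(C=O)ccc1OC(=O)C(C)(C)C | intermediate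
3 | 4-(hydroxymethyl)-2-methoxyphenyl pivalate | COc1cc(CO)ccc1OC(=O)C(C)(C)C | intermediate
4 | 4-(bromomethyl)-2-methoxyphenyl pivalate | COc1cc(CBr)ccc1OC(=O)C(C)(C)C | intermediate
5 | 4-(benzyloxy)-3-methoxybenzaldehyde | COc1cc(C=O)ccc1OCc1ccccc1 | intermediate
6 | (S)-4-benzyl-1,3-oxazolidin-2-one | O=C1N[C@@H](Cc2ccccc2)CO1 | starting material
7 | methyl 4-chloro-4-oxobutanoate | COC(=O)CCC(=O)Cl | starting material
8 | methyl 4-[(4S)-4-benzyl-2-oxooxazolidin-3-yl]-4-oxobutanoate | COC(=O)CCC(=O)N1[C@@H](Cc2ccccc2)COC1=O | intermediate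
9 | (3R, carbinol S) O-TMS anti-aldol adduct | COc1cc([C@@H](O[Si](C)(C)C)[C@@H](CC(=O)OC)C(=O)N2[C@@H](Cc3ccccc3)COC2=O)ccc1OCc1ccccc1 | intermediate
10 | (2S,3R)-2-[4-(benzyloxy)-3-methoxyphenyl]-5-oxooxolane-3-carboxylic acid | COc1cc([C@H]2OC(=O)C[C@H]2C(=O)O)ccc1OCc1ccccc1 | intermediate
11 | (2S,3R,4R)-2-[4-(benzyloxy)-3-methoxyphenyl]-4-{[3-methoxy-4-(pivaloyloxy)phenyl]methyl}-5-oxooxolane-3-carboxylic acid | COc1cc([C@H]2OC(=O)[C@H](Cc3ccc(OC(=O)C(C)(C)C)c(OC)c3)[C@H]2C(=O)O)ccc1OCc1ccccc1 | intermediate
12 | (2S,3R)-2-{(S)-[4-(benzyloxy)-3-methoxyphenyl](hydroxy)methyl}-3-[(4-hydroxy-3-methoxyphenyl)methyl]butane-1,4-diol | COc1cc([C@@H](O)[C@H](CO)[C@H](CO)Cc2ccc(O)c(OC)c2)ccc1OCc1ccccc1 | intermediate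
13 | 4′-O-benzyl ether of the target | COc1cc([C@@H](O)[C@@H]2CO[C@H](c3ccc(O)c(OC)c3)[C@H]2CO)ccc1OCc1ccccc1 | intermediate
14 | 4-[(2S,3R,4S)-4-[(S)-hydroxy(4-hydroxy-3-methoxyphenyl)methyl]-3-(hydroxymethyl)oxolan-2-yl]-2-methoxyphenol | COc1cc([C@@H](O)[C@@H]2CO[C@H](c3ccc(O)c(OC)c3)[C@H]2CO)ccc1O | target

**Totals**
Total steps: 11. Longest linear sequence: 7 (steps 5–11 from 6 + 7, or steps 1–3 then 8–11 from vanillin).

**Three steps most likely to fail**
- **Step 10 (DDQ quinone-methide cyclisation).** Product 13 is itself a p-hydroxybenzyl ether and may be oxidised further, and the C7′ carbinol may be oxidised. Fallback: carry oxygen at C7 from the C–C bond formation by using aldehyde 2 instead of bromide 4 in step 8 (dianion aldol; C7 configuration is irrelevant). After reduction, the quinone methide is then generated by dehydration of the p-hydroxybenzylic alcohol, with no oxidant, and cyclises the same way.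
- **Step 6 (Mg anti-aldol on an ester-bearing imide with an electron-rich aldehyde).** Conversion and diastereoselectivity are uncertain for this substrate. Fallback: Evans boron syn-aldol/lactonisation with the (R)-auxiliary, which gives the trans-lactone with correct C8′ and epimeric C7′; then invert C7′ by opening to the hydroxy acid and Mitsunobu relactonisation to the cis-lactone 10.
- **Step 8 (dianion alkylation).** Carboxylate O-benzylation or low conversion could compete. Fallback: set C8 by reagent control before the aldol (Evans alkylation of an N-(3-arylpropanoyl)oxazolidinone with tert-butyl bromoacetate, then the auxiliary-controlled anti-aldol on the acyclic chain), giving up the lactone template.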